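Numbering: flavanone locants (O1, C2, C3, C4, C4a, C5–C8, C8a; doubled primes for the half that carries the 4-hydroxyphenyl group) are used for the target and for all intermediates.

## Structural features

The target is a 3,3''-linked biflavanone: two 5,7-dihydroxychroman-4-one units (rings A/C and A''/C'') are joined only by the C3–C3'' single bond, with a 4-methoxyphenyl group on C2 and a 4-hydroxyphenyl group on C2''. C2, C3, C3'' and C2'' form an unbroken row of four stereocentres (2S,3R,3''R,2''S); each pyranone ring is 2,3-trans and the two halves have the same handedness, but the molecule is not C2-symmetric because only one aryl oxygen is methylated. C2 and C2'' are 4-oxygenated benzylic ether carbons β to a carbonyl group, so base can open ring C through the C3 enolate, acid can ionise the C2–O1 bond, and a free 4'''-phenoxide could open ring C'' as a quinone methide. C3 and C3'' are enolisable and are the only centres that can be corrected late; the five phenols make late base chemistry and selective protection unattractive. The real difficulty is to place two different aryl groups on a four-centre array with absolute control at C2/C2'', and then to bring in two phloroglucinol rings without a set of phenol protecting groups. The key step uses the fact that each ring A is an acylphloroglucinol: C8a carries O1, C4a carries C4, and C5–C8 have the oxidation pattern of a β-keto ester chain. A four-carbon chain on C8a of a 2-aryl-2,3-dihydropyran-4-one (which already holds O1, C2, C3, C4, C4a and C8a) therefore needs only the C4a–C5 bond to become ring A, and the same holds for ring A''.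

## Logic of the disconnections

18 from 16. No skeletal bond is cut; 16 differs from 18 in the O–CH2OCH3 bond at O4''' and in the configuration at C3 and C3''. The aldol chemistry used earlier delivers each C2/C3 pair as a syn pair, which becomes a 2,3-cis ring. C3 can be inverted safely only when ring A is aromatic: the C3 enol of a monocyclic dihydropyranone is a 2H-pyran that opens to a dienone and would lose C2, whereas the C3 enol of a chromanone is a 2H-chromene. The gain is that one acid step removes the protecting group and sets two stereocentres. The demand is that enolisation at C3/C3'' must be faster than ionisation of the C2–O1 bonds.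

16 from 15. The bonds C4a–C5 and C4a''–C5'' are cut, which opens rings A and A'' to β-keto ester chains on C8a and C8a''. This removes both aromatic rings and all four ring-A phenols in one operation and leaves a precursor with a single protecting group. The forward step must make the vinylogous α-carbon C4a acylate the ester twice, in preference to every other enolate reaction, and must leave C2/C3 and C2''/C3'' alone.

15 from 13 and two molecules of 14. The bonds C6–C7 and C6''–C7'' are cut, so the acidic β-keto ester appears only one step before it is used. Each aldehyde group of 13 is joined to one molecule of the diazo ester 14 without base; the demand is that the enolisable dialdehyde reacts faster than it condenses with itself.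

13 from 12. Only the aldehyde oxygens are exchanged for acetals, so that C7 and C7'' pass through the organometallic step as inert groups. The hydrolysis must spare the aryl acetal on O4''' and the two vinylogous esters.

12 from 11. The bonds O1–C8a and O1''–C8a'' are cut, giving two β-hydroxy ynones. An ynone is chosen instead of a saturated polyketone chain for a structural reason. After the lactones are opened, each hydroxyl is γ to the ketone of the other half. With a CH2 next to that ketone the five-membered lactol would lose water to an enol ether conjugated with the chain, in competition with the six-membered ring. An ynone has no such hydrogen, and conjugate addition is possible only in the six-membered sense. The forward step must be neutral so that the free benzylic carbinols keep their configuration.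

11 from 9 and two molecules of 10. The bonds C4–C4a and C4''–C4a'' are cut, one for each lactone carbonyl, so the forward step consumes two acetylides per molecule of 9. Both acyl groups and both carbinol oxygens are then stored in 9, each carbinol oxygen being the leaving group of the acyl carbon of the other half, so no hydroxyl protection is needed. The nucleophile must add exactly once to each lactone and must not deprotonate the bridgeheads.

9 from 6 and 7. The bond C2''–C3'' and the lactone bond O–C4 are cut. The bicycle can only be cis-fused and prefers exo aryl groups, so C3'' and C2'' follow from C3. The forward step needs an enolate on the lactone side only, and ring closure of the adduct that sits cis to the imide.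

6 from 3 and 4. The bond C2–C3 and the lactone bond O–C4'' are cut; this is the step that introduces absolute configuration, through the auxiliary. The aldol must give the syn adduct, which lactonises to the 2,3-trans lactone.

3 from 1 and 2. The N–acyl bond is cut; both pieces are commercial. The acid chloride must react in preference to the ester.

## Other disconnections considered

Alternative 1: The cut is made at O1–C8a and C4–C4a, and at the doubly primed counterparts, so that both phloroglucinol rings arrive as an aryne and the remaining C6–C3–C3–C6 core as the (E,E)-bis(arylidene)succinic acid A1.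

- Forward step: two equivalents of 3,5-bis(methoxymethoxy)benzyne, released with CsF from the silyl triflate A2, would insert into the two C(O)–OH bonds of A1. The carboxylate oxygen adds to the aryne carbon remote from the flanking alkoxy group and the aryl anion takes up the acyl group, giving the α,α'-linked bis(2'-hydroxychalcone) A3. Four bonds form and no ring closes.
- In its favour: A1 is two Stobbe-type condensations away from a succinate, and acyl-transfer insertion of arynes into carboxylic acids is an established reaction. In convergence and in precedent for the bond-forming event this plan is better than the chosen one.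
- Against it here: A3 has no stereocentre. C2, C3, C3'' and C2'' would all have to be created in a double oxa-Michael closure of an α-substituted chalcone, for which neither absolute nor relative control is available. A1 is also prone to close to its cyclic anhydride, and A2 needs its own multistep preparation.
- Comparison: on structure the chosen plan fixes C2/C2'' by an auxiliary before any ring exists; on mechanism the alternative is the safer bond construction; on step economy the two are about equal once A2 is counted. The alternative carries five acetal groups against one.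

Alternative 2: The cut is C2''–C3'' together with the lactone bond O–C4.

- Forward step: the lithium enolate (LiN(SiMe3)2) of the trans-paraconic ester A4 would add to a protected 4-hydroxybenzaldehyde, and the new alkoxide would close onto the C4 ester to give the exo,exo bis-lactone A5.
- In its favour: it is a known reaction type and it locks C2, C3, C3'' and C2'' into one rigid cis-fused bicycle. As a stereodefining key step it is better than the chosen key step, which creates no stereocentre. The chosen route in fact uses the same kind of step (step 3), and 9 is the mirror image of A5; on the stereochemical template the two plans are equal.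
- Against it here: in A5 the bridgeheads have the configuration of C3/C3'' of the target, but the carbinol carbons are opposite to C2/C2''. The endgame therefore has to add two complete trioxygenated aryl-metal reagents to hindered lactone carbonyls (four more phenol protecting groups), and then close both pyranone rings by displacement at 4-alkoxybenzylic carbons with inversion, where ionisation competes. The ester in A4 can also be deprotonated at C3, which leads to β-elimination of the lactone oxygen; the imide in 6 suppresses this.
- Comparison: the alternative relies on known aryl-addition chemistry, whereas the chosen plan accepts an unprecedented ring construction in return for unprotected rings A and A''. Step counts are similar.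

Alternative 3: After exchanging C4=O/C3–H for a C3=C4 double bond in both halves, the cut is made at C3=C4 and C3''=C4'', which leads back to the but-2-yne-1,4-diol bis(aryl ether) A6.

- Forward step: with the second-generation Grubbs catalyst (H2IMes)(PCy3)Cl2Ru=CHPh, the carbene formed at one ortho-vinyl group would add across the alkyne, close the first 2H-chromene and pass the carbene to C3'', which closes the second ring on the other vinyl group. The product would be the 2,2'-diaryl-3,3'-bi(2H-chromene) A7.
- In its favour: tandem ring-closing enyne metathesis is well established (better precedent than the chosen key step), the C3–C3'' bond is present from the start as the alkyne, and C2/C2'' could come from asymmetric alkynylation of the two aldehydes.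
- Against it here: A6 needs two ether bonds between hindered ortho-vinyl phenols and secondary 4-alkoxybenzylic propargylic carbons, formed with stereochemical fidelity. After metathesis both C3=C4 bonds of a conjugated diene must be converted regioselectively into C4 ketones with C3–H cis to the C2 aryl group. 2-Aryl-2H-chromenes can also open electrocyclically and lose C2, and five acetal groups remain to be removed.
- Comparison: the chosen plan has C4 at the ketone oxidation level throughout and needs no redox correction. The alternative is at best equal in step count.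

Key step: step 8

Assumption: 7, 10 and 14 are taken as catalogue compounds (7 is otherwise one O-alkylation away from the corresponding phenol).

Remark on the chemistry: the key-step precursor 15 and its product 16 have the skeletons that the double Claisen disconnection calls for, but they are carried with 2,3-cis rings and, in 15, with ethyl in place of methyl esters. The alkoxide is lost in the key step, and C3/C3'' are set after ring A exists (step 9).

Remark on stoichiometry: 9 carries two lactone carbonyls and 13 carries two aldehyde groups, so steps 4 and 7 each consume two molecules of the partner (10 and 14) per molecule of substrate.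

## Route

Step 1
Reactants: 1 (S)-4-benzyl-1,3-oxazolidin-2-one; 2 methyl 4-chloro-4-oxobutanoate
Product: 3 methyl 4-[(4S)-4-benzyl-2-oxo-1,3-oxazolidin-3-yl]-4-oxobutanoate
Conditions: n-BuLi, THF, −78 °C; then 2, −78 → 0 °C
Reagents that add atoms: none
Why: N-Acylation of the lithium salt of 1 by the acid chloride; at −78 °C the acyl chloride reacts far faster than the methyl ester, so only the imide should form.

Step 2
Reactants: 3 methyl 4-[(4S)-4-benzyl-2-oxo-1,3-oxazolidin-3-yl]-4-oxobutanoate; 4 4-methoxybenzaldehyde
Product: 6 (4S)-4-benzyl-3-{[(2S,3S)-2-(4-methoxyphenyl)-5-oxooxolan-3-yl]carbonyl}-1,3-oxazolidin-2-one (2,3-trans lactone), via syn-aldol adduct 5 (not isolated)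
Conditions: Bu2BOTf, iPr2NEt, CH2Cl2, 0 °C; 4, −78 → 0 °C; MeOH, pH 7 buffer, H2O2, 0 °C; then PPTS (cat.), CH2Cl2, rt
Reagents that add atoms: none
Why: Auxiliary-controlled boron aldol (Evans syn-aldol): the Z-boron enolate reacts through a Zimmerman–Traxler chair on the face away from the benzyl group, which sets the carbinol carbon (later C2) and the α-carbon (later C3) both S. The γ-hydroxy ester then closes by 5-exo-trig lactonisation with loss of methanol, placing aryl and imide trans on the ring.

Step 3
Reactants: 6 (4S)-4-benzyl-3-{[(2S,3S)-2-(4-methoxyphenyl)-5-oxooxolan-3-yl]carbonyl}-1,3-oxazolidin-2-one; 7 4-(methoxymethoxy)benzaldehyde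
Product: 9 (1S,4S,5S,8S)-4-[4-(methoxymethoxy)phenyl]-8-(4-methoxyphenyl)-3,7-dioxabicyclo[3.3.0]octane-2,6-dione (cis-fused; both aryl groups exo), via cis-aldolate 8 (not isolated)
Conditions: LiN(SiMe3)2 (1.0 equiv), THF, −78 °C; 7, −78 → 0 °C; AcOH
Reagents that add atoms: none
Why: Lactone-enolate aldol followed by intramolecular acyl transfer: the base removes a lactone α-proton (the imide α-H is tertiary and shielded by allylic strain), and retro-aldol exchange lets the adduct lying cis to the imide expel the oxazolidinone (5-exo-trig). The fusion can only be cis, which fixes the second bridgehead relative to the first, and the closure that puts the aryl group on the convex face should be the faster one, so later C2'' is S.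

Step 4
Reactants: 9 (1S,4S,5S,8S)-4-[4-(methoxymethoxy)phenyl]-8-(4-methoxyphenyl)-3,7-dioxabicyclo[3.3.0]octane-2,6-dione; 10 4,4-diethoxybut-1-yne (two molecules, one for each lactone carbonyl)
Product: 11 (6S,7S)-1,1,12,12-tetraethoxy-6-[(S)-hydroxy(4-methoxyphenyl)methyl]-7-{(S)-hydroxy[4-(methoxymethoxy)phenyl]methyl}dodeca-3,9-diyne-5,8-dione (open form of the bicyclic bis-lactol)
Conditions: 10 (2.2 equiv), n-BuLi (2.1 equiv), THF, −78 °C; then 9 (1.0 equiv), −78 °C; aq. NH4Cl
Reagents that add atoms: 4,4-diethoxybut-1-yne, the second molecule of 10 (C#CCC(OCC)OCC)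
Why: Addition of a lithium acetylide to a lactone carbonyl stops at the lactol alkoxide, so each of the two lactones should take up exactly one alkyne (two molecules of 10 per molecule of 9) and give a β-hydroxy ynone, with the C–O bonds at both carbinol carbons untouched. The acetylide is too weak a base to enolise the bridgeheads, which would open the lactones by β-elimination.

Step 5
Reactants: 11 (6S,7S)-1,1,12,12-tetraethoxy-6-[(S)-hydroxy(4-methoxyphenyl)methyl]-7-{(S)-hydroxy[4-(methoxymethoxy)phenyl]methyl}dodeca-3,9-diyne-5,8-dione
Product: 12 (2S,2'S,3S,3'S)-6,6'-bis(2,2-diethoxyethyl)-2-(4-methoxyphenyl)-2'-[4-(methoxymethoxy)phenyl]-2,2',3,3'-tetrahydro-4H,4'H-[3,3'-bipyran]-4,4'-dione (both rings 2,3-cis)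
Conditions: (Ph3P)AuNTf2 (5 mol%), CH2Cl2, rt
Reagents that add atoms: none
Why: Known 6-endo-dig cycloisomerisation of β-hydroxy ynones to 2,3-dihydropyran-4-ones under π-acid catalysis: each hydroxyl is β to its own ynone and γ to the other (which would need a seven-membered ring), and the lactols are only a reversible resting state because an ynone has no α-hydrogen through which they could dehydrate. O1–C8a and O1''–C8a'' form with retention at C2/C2''; without base or protic acid the 2,3-cis relationship should be kept.

Step 6
Reactants: 12 (2S,2'S,3S,3'S)-6,6'-bis(2,2-diethoxyethyl)-2-(4-methoxyphenyl)-2'-[4-(methoxymethoxy)phenyl]-2,2',3,3'-tetrahydro-4H,4'H-[3,3'-bipyran]-4,4'-dione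
Product: 13 2,2'-[(2S,2'S,3S,3'S)-2-(4-methoxyphenyl)-2'-[4-(methoxymethoxy)phenyl]-4,4'-dioxo-3,3',4,4'-tetrahydro-2H,2'H-[3,3'-bipyran]-6,6'-diyl]diacetaldehyde
Conditions: PPTS (cat.), acetone–H2O, 40 °C; used crude
Reagents that add atoms: water (O)
Why: Mild acid-catalysed hydrolysis of the diethyl acetals; these conditions should leave the aryl methoxymethyl ether and the vinylogous esters intact. The dialdehyde is taken on at once because its CH2 groups are doubly activated.

Step 7
Reactants: 13 2,2'-[(2S,2'S,3S,3'S)-2-(4-methoxyphenyl)-2'-[4-(methoxymethoxy)phenyl]-4,4'-dioxo-3,3',4,4'-tetrahydro-2H,2'H-[3,3'-bipyran]-6,6'-diyl]diacetaldehyde; 14 ethyl diazoacetate (two molecules, one for each aldehyde group)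
Product: 15 diethyl 4,4'-[(2S,2'S,3S,3'S)-2-(4-methoxyphenyl)-2'-[4-(methoxymethoxy)phenyl]-4,4'-dioxo-3,3',4,4'-tetrahydro-2H,2'H-[3,3'-bipyran]-6,6'-diyl]bis(3-oxobutanoate)
Conditions: 14 (2.4 equiv), SnCl2 (10 mol%), CH2Cl2, rt
Reagents that add atoms: ethyl diazoacetate, the second molecule of 14 (CCOC(=O)C=[N+]=[N-])
Why: Roskamp reaction, run once on each aldehyde group: the tin-activated aldehyde is attacked by the diazo carbon, and a 1,2-hydride shift with loss of N2 gives the β-keto ester. C6–C7 and C6''–C7'' form under non-basic conditions, so the C2/C3 pairs are not at risk.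

Step 8
Reactants: 15 diethyl 4,4'-[(2S,2'S,3S,3'S)-2-(4-methoxyphenyl)-2'-[4-(methoxymethoxy)phenyl]-4,4'-dioxo-3,3',4,4'-tetrahydro-2H,2'H-[3,3'-bipyran]-6,6'-diyl]bis(3-oxobutanoate)
Product: 16 (2S,2'S,3S,3'S)-5,5',7,7'-tetrahydroxy-2-(4-methoxyphenyl)-2'-[4-(methoxymethoxy)phenyl]-[3,3'-bichromane]-4,4'-dione (both rings 2,3-cis)
Conditions: Mg(OMe)2 (8 equiv), MeOH–THF, 50 °C; then AcOH, 0 °C
Reagents that add atoms: none
Why: Proposed new method: Mg(OMe)2 converts each side chain into its magnesium enolates, and proton exchange in methanol makes the C8 carbanion available; C8 is the γ-position of the vinylogous ester O1–C8a=C4a–C4=O, so its charge is delivered to C4a. C4a then adds to the magnesium-bound ester carbonyl C5 in a 6-(enolexo)-exo-trig closure (ring atoms C4a, C5, C6, C7, C8, C8a), ethoxide leaves, and two enolisations give the 5,7-dihydroxy arene; ring A'' closes in the same way and independently. The closest known reaction type is the Mg(OMe)2-mediated Claisen cyclisation of open-chain 3,5,7-trioxo esters to 2-acylphloroglucinols; here the 5-oxo group is already tied up as the ring enol ether O1–C8a. No stereocentre is formed, and C2/C3 and C2''/C3'' should be left alone because the far more acidic side-chain protons are removed first, which leaves C3–H as the least acidic site. The step needs Claisen over aldol folding, C- over O-acylation and no opening of the pyranone rings. These are secured by the vinylogous-ester character of C4 (poor aldol acceptor for C6), by O1 being alkylated (no enol lactonisation to a pyranone), by the chain length that lets only C4a reach C5 through a six-membered transition state, and by the irreversible aromatisation. The acetal on O4''' keeps that oxygen from becoming a phenoxide that could open ring C'' as a quinone methide.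

Step 9
Reactants: 16 (2S,2'S,3S,3'S)-5,5',7,7'-tetrahydroxy-2-(4-methoxyphenyl)-2'-[4-(methoxymethoxy)phenyl]-[3,3'-bichromane]-4,4'-dione
Product: 18 (2S,2'S,3R,3'R)-5,5',7,7'-tetrahydroxy-2-(4-hydroxyphenyl)-2'-(4-methoxyphenyl)-[3,3'-bichromane]-4,4'-dione (CNP0196568.1), via cis,cis-pentaphenol 17 (not isolated)
Conditions: HCl (2 M), MeOH–THF, 50 °C
Reagents that add atoms: none
Why: Acidic methanolysis of the aryl methoxymethyl ether; in the same medium the C4/C4'' ketones enolise toward C3/C3'', and these enols are 2H-chromen-4-ols that cannot ring-open without losing the aromaticity of ring A. Each ring should therefore relax from 2,3-cis (C3 substituent axial) to the 2,3-trans diequatorial arrangement, so C3 and C3'' are set under thermodynamic control by the untouched S centres C2 and C2''.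

## Compound list

1 | (S)-4-benzyl-1,3-oxazolidin-2-one | O=C1N[C@@H](Cc2ccccc2)CO1 | starting material
2 | methyl 4-chloro-4-oxobutanoate | COC(=O)CCC(Cl)=O | starting material
3 | methyl 4-[(4S)-4-benzyl-2-oxo-1,3-oxazolidin-3-yl]-4-oxobutanoate | COC(=O)CCC(=O)N1C(=O)OC[C@@H]1Cc1ccccc1 | intermediate
4 | 4-methoxybenzaldehyde | COc1ccc(C=O)cc1 | starting material
5 | methyl (3S)-4-[(4S)-4-benzyl-2-oxo-1,3-oxazolidin-3-yl]-3-[(S)-hydroxy(4-methoxyphenyl)methyl]-4-oxobutanoate (syn-aldol adduct) | COC(=O)C[C@@H]([C@H](O)c1ccc(OC)cc1)C(=O)N1C(=O)OC[C@@H]1Cc1ccccc1 | intermediate (not isolated)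
6 | (4S)-4-benzyl-3-{[(2S,3S)-2-(4-methoxyphenyl)-5-oxooxolan-3-yl]carbonyl}-1,3-oxazolidin-2-one | COc1ccc([C@H]2OC(=O)C[C@@H]2C(=O)N2C(=O)OC[C@@H]2Cc2ccccc2)cc1 | intermediate
7 | 4-(methoxymethoxy)benzaldehyde | COCOc1ccc(C=O)cc1 | starting material
8 | (4S)-4-benzyl-3-{[(2S,3S,4S)-4-{(S)-hydroxy[4-(methoxymethoxy)phenyl]methyl}-2-(4-methoxyphenyl)-5-oxooxolan-3-yl]carbonyl}-1,3-oxazolidin-2-one (formed as its lithium alkoxide) | COc1ccc([C@H]2OC(=O)[C@H]([C@H](O)c3ccc(OCOC)cc3)[C@@H]2C(=O)N2C(=O)OC[C@@H]2Cc2ccccc2)cc1 | intermediate (not isolated)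
9 | (1S,4S,5S,8S)-4-[4-(methoxymethoxy)phenyl]-8-(4-methoxyphenyl)-3,7-dioxabicyclo[3.3.0]octane-2,6-dione | O=C1O[C@H](c2ccc(OCOC)cc2)[C@H]2C(=O)O[C@H](c3ccc(OC)cc3)[C@@H]12 | intermediate
10 | 4,4-diethoxybut-1-yne | C#CCC(OCC)OCC | starting material
11 | (6S,7S)-1,1,12,12-tetraethoxy-6-[(S)-hydroxy(4-methoxyphenyl)methyl]-7-{(S)-hydroxy[4-(methoxymethoxy)phenyl]methyl}dodeca-3,9-diyne-5,8-dione | COc1ccc([C@@H](O)[C@@H](C(=O)C#CCC(OCC)OCC)[C@H](C(=O)C#CCC(OCC)OCC)[C@H](O)c2ccc(OCOC)cc2)cc1 | intermediate
12 | (2S,2'S,3S,3'S)-6,6'-bis(2,2-diethoxyethyl)-2-(4-methoxyphenyl)-2'-[4-(methoxymethoxy)phenyl]-2,2',3,3'-tetrahydro-4H,4'H-[3,3'-bipyran]-4,4'-dione | COc1ccc([C@H]2OC(CC(OCC)OCC)=CC(=O)[C@H]2[C@@H]2C(=O)C=C(CC(OCC)OCC)O[C@@H]2c2ccc(OCOC)cc2)cc1 | intermediate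
13 | 2,2'-[(2S,2'S,3S,3'S)-2-(4-methoxyphenyl)-2'-[4-(methoxymethoxy)phenyl]-4,4'-dioxo-3,3',4,4'-tetrahydro-2H,2'H-[3,3'-bipyran]-6,6'-diyl]diacetaldehyde | COc1ccc([C@H]2OC(CC=O)=CC(=O)[C@H]2[C@@H]2C(=O)C=C(CC=O)O[C@@H]2c2ccc(OCOC)cc2)cc1 | intermediate
14 | ethyl diazoacetate | CCOC(=O)C=[N+]=[N-] | starting material
15 | diethyl 4,4'-[(2S,2'S,3S,3'S)-2-(4-methoxyphenyl)-2'-[4-(methoxymethoxy)phenyl]-4,4'-dioxo-3,3',4,4'-tetrahydro-2H,2'H-[3,3'-bipyran]-6,6'-diyl]bis(3-oxobutanoate) (key-step precursor) | COc1ccc([C@H]2OC(CC(=O)CC(=O)OCC)=CC(=O)[C@H]2[C@@H]2C(=O)C=C(CC(=O)CC(=O)OCC)O[C@@H]2c2ccc(OCOC)cc2)cc1 | intermediate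
16 | (2S,2'S,3S,3'S)-5,5',7,7'-tetrahydroxy-2-(4-methoxyphenyl)-2'-[4-(methoxymethoxy)phenyl]-[3,3'-bichromane]-4,4'-dione (key-step product) | COc1ccc([C@H]2Oc3cc(O)cc(O)c3C(=O)[C@H]2[C@@H]2C(=O)c3c(O)cc(O)cc3O[C@@H]2c2ccc(OCOC)cc2)cc1 | intermediate
17 | (2S,2'S,3S,3'S)-5,5',7,7'-tetrahydroxy-2-(4-hydroxyphenyl)-2'-(4-methoxyphenyl)-[3,3'-bichromane]-4,4'-dione | COc1ccc([C@H]2Oc3cc(O)cc(O)c3C(=O)[C@H]2[C@@H]2C(=O)c3c(O)cc(O)cc3O[C@@H]2c2ccc(O)cc2)cc1 | intermediate (not isolated)
18 | (2S,2'S,3R,3'R)-5,5',7,7'-tetrahydroxy-2-(4-hydroxyphenyl)-2'-(4-methoxyphenyl)-[3,3'-bichromane]-4,4'-dione | COc1ccc([C@H]2Oc3cc(O)cc(O)c3C(=O)[C@@H]2[C@H]2C(=O)c3c(O)cc(O)cc3O[C@@H]2c2ccc(O)cc2)cc1 | target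

## Step count and least certain steps

Total step count: 9. Longest linear sequence: 9 steps (1 and 2 to 18); 4, 7, 10 and 14 enter as commercial reagents, 10 and 14 each with two molecules per molecule of substrate.

Step 8 (key step, proposed new method). The most likely failure is that the side chains rest as unreactive magnesium β-keto ester chelates, so that C4a never attacks C5, or that methoxide cleaves the chain by retro-Claisen reaction. A second risk is deprotonation at C3, which would open ring C and erase C2. Fallback (known reactions only): the synthesis is repeated from 2 in the mirror-image series and ring A is made before ring C.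

- (R)-4-Benzyl-1,3-oxazolidin-2-one F1 is acylated with 2 to the imide F2.
- The boron aldol with 4 gives, through the syn-aldol adduct F3, the lactone F4.
- Aldol and acyl transfer with 7 gives, through the aldolate F5, the bis-lactone F6 (identical with A5).
- The trianion of methyl 3,5-dioxohexanoate F7 (LiN(iPr)2, THF; two molecules per molecule of F6) is acylated at its terminal carbon by both lactone carbonyls to give the bis(hydroxy tetraketo ester) F8.
- Mg(OMe)2 in methanol then performs the known Claisen cyclisation of each open 3,5,7-trioxo ester chain to the bis(acylphloroglucinol) diol F9. Any five-membered lactol or enol ether formed from F8 is reopened when the ring becomes aromatic.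
- Mitsunobu closure (PPh3, DIAD) of an ortho-phenol onto each benzylic carbinol inverts C2 and C2'' and gives the 2,3-trans biflavanone methoxymethyl ether F10. In this series C3 and C3'' already have the target configuration.
- HCl in methanol at room temperature removes the acetal, and the route is rejoined at 18.

This detour also makes step 9 unnecessary.

Step 9. The most likely failure is that ionisation of the 4-alkoxybenzylic C2–O1 bonds competes with enolisation at C3/C3''; the relay from C2 to C3 would then be lost and diastereomers would form. The equilibrium may also stop short of the trans,trans isomer. Fallback: the same reactions are run from 2 in the mirror-image series, so that the acid has to correct C2/C2'' instead of C3/C3''.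

- F1, F2, F4 and F6 are made as above.
- Steps 4 to 8 then give the mirror images of 11, 12, 13, 15 and 16: the bis(hydroxy ynone) F11, the bis(dihydropyranone) acetal F12, the dialdehyde F13, the bis(β-keto ester) F14 and the (2R,3R,2''R,3''R)-biflavanone methoxymethyl ether F15.
- In F15, C3 and C3'' already have the target configuration. The same acid now acts through reversible C2–O1 ionisation and re-closure trans to the C3 substituent, via the pentaphenol F16, and the route is rejoined at 18.

The side reaction of the main route thus becomes the productive step.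

Step 3. The most likely failure is that the aldolate forms on the face away from the imide and does not revert, so that no acyl transfer takes place. The bicycle, once formed, may also be opened by residual base through β-elimination from a bridgehead enolate. Fallback from 6, rejoining at 9:

- LiOH/H2O2 removes the auxiliary and gives the lactone acid F17.
- Its dianion (2 equiv LiN(SiMe3)2; the carboxylate α-position is not deprotonated) adds to 7 to give the hydroxy acid F18.
- Catalytic camphorsulfonic acid in CH2Cl2 closes the second lactone under thermodynamic control: loss of water gives the alkylidene lactone, the carboxylic acid adds to the benzylic carbon, and the bridgehead is protonated cis.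

No base is present once the bicycle exists.

Step 5. The most likely failure is that the bis-lactol does not open, or that a lactol loses water toward the bridgehead carbon and gives an alkynyl dihydrofuran, so that the hydroxyl never reaches its own ynone. Fallback from 11, rejoining at 12: diethylamine in ethanol adds to both ynones to give the bis(β-diethylamino enone) F19. Acetic acid then lets each hydroxyl displace the amine at C8a by addition–elimination, which can only give the six-membered vinylogous ester.

Step 7. The most likely failure is enolisation and self-condensation of the dialdehyde, whose CH2 groups lie between an aldehyde and a vinylogous ester, before the diazo ester adds. Fallback from 13, rejoining at 15: Pinnick oxidation (NaClO2, NaH2PO4, 2-methylbut-2-ene) gives the diacid F20. Carbonyldiimidazole converts it into the bis(acyl imidazolide) F21, which is homologated with Mg(O2CCH2CO2Et)2 by decarboxylative Claisen condensation.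

## Further compounds

F1 | step 8 | (R)-4-benzyl-1,3-oxazolidin-2-one | O=C1N[C@H](Cc2ccccc2)CO1
F2 | step 8 | methyl 4-[(4R)-4-benzyl-2-oxo-1,3-oxazolidin-3-yl]-4-oxobutanoate | COC(=O)CCC(=O)N1C(=O)OC[C@H]1Cc1ccccc1
F3 | step 8 | mirror image of 5 (syn-aldol adduct, not isolated) | COC(=O)C[C@H]([C@@H](O)c1ccc(OC)cc1)C(=O)N1C(=O)OC[C@H]1Cc1ccccc1
F4 | step 8 | (4R)-4-benzyl-3-{[(2R,3R)-2-(4-methoxyphenyl)-5-oxooxolan-3-yl]carbonyl}-1,3-oxazolidin-2-one | COc1ccc([C@@H]2OC(=O)C[C@H]2C(=O)N2C(=O)OC[C@H]2Cc2ccccc2)cc1
F5 | step 8 | mirror image of 8 (aldolate, not isolated) | COc1ccc([C@@H]2OC(=O)[C@@H]([C@@H](O)c3ccc(OCOC)cc3)[C@H]2C(=O)N2C(=O)OC[C@H]2Cc2ccccc2)cc1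
F6 | step 8 | (1R,4R,5R,8R)-4-[4-(methoxymethoxy)phenyl]-8-(4-methoxyphenyl)-3,7-dioxabicyclo[3.3.0]octane-2,6-dione | O=C1O[C@@H](c2ccc(OCOC)cc2)[C@@H]2C(=O)O[C@@H](c3ccc(OC)cc3)[C@H]12
F7 | step 8 | methyl 3,5-dioxohexanoate | COC(=O)CC(=O)CC(C)=O
F8 | step 8 | dimethyl (8R,9R)-8-[(R)-hydroxy(4-methoxyphenyl)methyl]-9-{(R)-hydroxy[4-(methoxymethoxy)phenyl]methyl}-3,5,7,10,12,14-hexaoxohexadecanedioate (open form) | COc1ccc([C@H](O)[C@H](C(=O)CC(=O)CC(=O)CC(=O)OC)[C@@H](C(=O)CC(=O)CC(=O)CC(=O)OC)[C@@H](O)c2ccc(OCOC)cc2)cc1
F9 | step 8 | (2R,3R)-2-[(R)-hydroxy(4-methoxyphenyl)methyl]-3-{(R)-hydroxy[4-(methoxymethoxy)phenyl]methyl}-1,4-bis(2,4,6-trihydroxyphenyl)butane-1,4-dione | COc1ccc([C@H](O)[C@H](C(=O)c2c(O)cc(O)cc2O)[C@@H](C(=O)c2c(O)cc(O)cc2O)[C@@H](O)c2ccc(OCOC)cc2)cc1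
F10 | step 8 | (2S,2'S,3R,3'R)-5,5',7,7'-tetrahydroxy-2-(4-methoxyphenyl)-2'-[4-(methoxymethoxy)phenyl]-[3,3'-bichromane]-4,4'-dione | COc1ccc([C@H]2Oc3cc(O)cc(O)c3C(=O)[C@@H]2[C@H]2C(=O)c3c(O)cc(O)cc3O[C@@H]2c2ccc(OCOC)cc2)cc1
F11 | step 9 | mirror image of 11 | COc1ccc([C@H](O)[C@H](C(=O)C#CCC(OCC)OCC)[C@@H](C(=O)C#CCC(OCC)OCC)[C@@H](O)c2ccc(OCOC)cc2)cc1
F12 | step 9 | mirror image of 12 | COc1ccc([C@@H]2OC(CC(OCC)OCC)=CC(=O)[C@@H]2[C@H]2C(=O)C=C(CC(OCC)OCC)O[C@H]2c2ccc(OCOC)cc2)cc1
F13 | step 9 | mirror image of 13 | COc1ccc([C@@H]2OC(CC=O)=CC(=O)[C@@H]2[C@H]2C(=O)C=C(CC=O)O[C@H]2c2ccc(OCOC)cc2)cc1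
F14 | step 9 | mirror image of 15 | COc1ccc([C@@H]2OC(CC(=O)CC(=O)OCC)=CC(=O)[C@@H]2[C@H]2C(=O)C=C(CC(=O)CC(=O)OCC)O[C@H]2c2ccc(OCOC)cc2)cc1
F15 | step 9 | (2R,2'R,3R,3'R)-5,5',7,7'-tetrahydroxy-2-(4-methoxyphenyl)-2'-[4-(methoxymethoxy)phenyl]-[3,3'-bichromane]-4,4'-dione | COc1ccc([C@@H]2Oc3cc(O)cc(O)c3C(=O)[C@@H]2[C@H]2C(=O)c3c(O)cc(O)cc3O[C@H]2c2ccc(OCOC)cc2)cc1
F16 | step 9 | (2R,2'R,3R,3'R)-5,5',7,7'-tetrahydroxy-2-(4-hydroxyphenyl)-2'-(4-methoxyphenyl)-[3,3'-bichromane]-4,4'-dione | COc1ccc([C@@H]2Oc3cc(O)cc(O)c3C(=O)[C@@H]2[C@H]2C(=O)c3c(O)cc(O)cc3O[C@H]2c2ccc(O)cc2)cc1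
F17 | step 3 | (2S,3S)-2-(4-methoxyphenyl)-5-oxooxolane-3-carboxylic acid | COc1ccc([C@H]2OC(=O)C[C@@H]2C(=O)O)cc1
F18 | step 3 | (2S,3S,4R)-4-{hydroxy[4-(methoxymethoxy)phenyl]methyl}-2-(4-methoxyphenyl)-5-oxooxolane-3-carboxylic acid (carbinol configuration not fixed) | COc1ccc([C@H]2OC(=O)[C@@H](C(O)c3ccc(OCOC)cc3)[C@@H]2C(=O)O)cc1
F19 | step 5 | (6S,7S)-3,10-bis(diethylamino)-1,1,12,12-tetraethoxy-6-[(S)-hydroxy(4-methoxyphenyl)methyl]-7-{(S)-hydroxy[4-(methoxymethoxy)phenyl]methyl}dodeca-3,9-diene-5,8-dione (alkene geometry not fixed) | COc1ccc([C@@H](O)[C@@H](C(=O)C=C(CC(OCC)OCC)N(CC)CC)[C@H](C(=O)C=C(CC(OCC)OCC)N(CC)CC)[C@H](O)c2ccc(OCOC)cc2)cc1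
F20 | step 7 | 2,2'-[(2S,2'S,3S,3'S)-2-(4-methoxyphenyl)-2'-[4-(methoxymethoxy)phenyl]-4,4'-dioxo-3,3',4,4'-tetrahydro-2H,2'H-[3,3'-bipyran]-6,6'-diyl]diacetic acid | COc1ccc([C@H]2OC(CC(=O)O)=CC(=O)[C@H]2[C@@H]2C(=O)C=C(CC(=O)O)O[C@@H]2c2ccc(OCOC)cc2)cc1
F21 | step 7 | bis(acyl imidazolide) of F20 | COc1ccc([C@H]2OC(CC(=O)n3ccnc3)=CC(=O)[C@H]2[C@@H]2C(=O)C=C(CC(=O)n3ccnc3)O[C@@H]2c2ccc(OCOC)cc2)cc1
A1 | alternative 1 | (2E,3E)-2-(4-methoxybenzylidene)-3-[4-(methoxymethoxy)benzylidene]succinic acid | COc1ccc(/C=C(/C(=O)O)C(=C/c2ccc(OCOC)cc2)\C(=O)O)cc1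
A2 | alternative 1 | 3,5-bis(methoxymethoxy)-2-(trimethylsilyl)phenyl trifluoromethanesulfonate | COCOc1cc(OCOC)c([Si](C)(C)C)c(OS(=O)(=O)C(F)(F)F)c1
A3 | alternative 1 | α,α'-linked bis(2'-hydroxy-4',6'-bis(methoxymethoxy)chalcone) | COCOc1cc(OCOC)c(C(=O)/C(=C/c2ccc(OC)cc2)C(=C/c2ccc(OCOC)cc2)\C(=O)c2c(O)cc(OCOC)cc2OCOC)c(O)c1
A4 | alternative 2 | methyl (2R,3R)-2-(4-methoxyphenyl)-5-oxooxolane-3-carboxylate | COc1ccc([C@@H]2OC(=O)C[C@H]2C(=O)OC)cc1
A5 | alternative 2 | (1R,4R,5R,8R)-4-[4-(methoxymethoxy)phenyl]-8-(4-methoxyphenyl)-3,7-dioxabicyclo[3.3.0]octane-2,6-dione (exo,exo) | O=C1O[C@@H](c2ccc(OCOC)cc2)[C@@H]2C(=O)O[C@@H](c3ccc(OC)cc3)[C@H]12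
A6 | alternative 3 | but-2-yne-1,4-diol bis[3,5-bis(methoxymethoxy)-2-vinylphenyl] ether carrying 4-methoxyphenyl on C1 and 4-(methoxymethoxy)phenyl on C4 | COc1ccc([C@@H](Oc2cc(OCOC)cc(OCOC)c2C=C)C#C[C@H](Oc2cc(OCOC)cc(OCOC)c2C=C)c2ccc(OCOC)cc2)cc1
A7 | alternative 3 | 5,5',7,7'-tetrakis(methoxymethoxy)-2-(4-methoxyphenyl)-2'-[4-(methoxymethoxy)phenyl]-2H,2'H-3,3'-bichromene | COc1ccc([C@H]2Oc3cc(OCOC)cc(OCOC)c3C=C2C2=Cc3c(OCOC)cc(OCOC)cc3O[C@@H]2c2ccc(OCOC)cc2)cc1
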